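**Retrosynthetic overview**
1. Target ⇐ MnO2 oxidation of the C1 allylic alcohol; C9 angelate by late Yamaguchi esterification; C8 hydroxyl unmasked at the end.
2. Ten-membered carbocycle (formed last) ⇐ C1–C10 bond by intramolecular Nozaki–Hiyama–Kishi reaction of an alkenyl bromide with a C1 aldehyde.
3. α-Methylene lactone with C7 and C8 ⇐ C7–C8 bond by indium Barbier reaction of a 3-(bromomethyl)butenolide with an α-PMB-oxy aldehyde.
4. Butenolide (second ring, by ring-closing metathesis) ⇐ oxirane (first ring, Shi epoxidation) ⇐ (R)-epichlorohydrin + (E)-alkenyl iodide from pent-3-yn-1-ol.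
5. Aldehyde piece ⇐ new Pd-catalysed dynamic kinetic asymmetric etherification of racemic 2-(1-bromoethenyl)oxirane (sets C9).

**Assumptions**
- Locants follow germacranolide numbering with the lactone closed to C6: C1 ketone, C3/C4 oxirane (C15 methyl on C4), C6 lactone O–CH, C7, C8 CHOH, C9 CH–O-angelate, C10 C(=C14H2), C11–C13 methylene lactone; the target is then (3R,4R,6R,7R,8R,9R).
- 2-Bromoacrolein is taken as a purchased starting material (it is also made in one step from acrolein).
- The Trost ligand enantiomer used is the one that gives the (S) alcohol in step 9 (the spatial sense of (R)-2-alkoxybut-3-en-1-ols from butadiene monoepoxide).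

**Route**

Step 1
Reactants: 1 pent-3-yn-1-ol
Product: 2 tert-butyldimethyl(pent-3-yn-1-yloxy)silane
Conditions: TBSCl, imidazole, CH2Cl2, 0 °C → rt
Reagents that add atoms: tert-butyldimethylsilyl chloride, CC(C)(C)[Si](C)(C)Cl
Why: Standard silyl ether formation protects the future C1 hydroxyl through the organometallic steps and creates no stereocentre.

Step 2
Reactants: 2 tert-butyldimethyl(pent-3-yn-1-yloxy)silane
Product: 4 tert-butyl{[(3E)-4-iodopent-3-en-1-yl]oxy}dimethylsilane, via alkenylzirconocene chloride 3 (not isolated)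
Conditions: Cp2Zr(H)Cl (1.6 equiv), THF, rt → 40 °C; then I2, 0 °C
Reagents that add atoms: iodine, II
Why: Hydrozirconation is a syn addition that after equilibration places zirconium on the methyl-bearing alkyne carbon, and iodinolysis with retention gives the (E)-alkenyl iodide that fixes the C3=C4 geometry.

Step 3
Reactants: 4 tert-butyl{[(3E)-4-iodopent-3-en-1-yl]oxy}dimethylsilane; 5 (R)-epichlorohydrin
Product: 7 (2R,4E)-7-[(tert-butyldimethylsilyl)oxy]-1-chloro-4-methylhept-4-en-2-ol, via alkenyllithium 6 (not isolated)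
Conditions: t-BuLi (2.1 equiv), Et2O, −78 °C; then BF3·OEt2, 5, −78 °C
Reagents that add atoms: none
Why: Iodine–lithium exchange with retention of alkene geometry followed by BF3-assisted SN2 opening of the epoxide at its CH2 terminus forms the C4–C5 bond, and the C6 carbinol configuration comes unchanged from the chiral pool.

Step 4
Reactants: 7 (2R,4E)-7-[(tert-butyldimethylsilyl)oxy]-1-chloro-4-methylhept-4-en-2-ol
Product: 9 (3R,5E)-8-[(tert-butyldimethylsilyl)oxy]-5-methylocta-1,5-dien-3-ol, via terminal epoxide 8 (not isolated)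
Conditions: Me3S+ I− (4 equiv), n-BuLi (4 equiv), THF, −10 °C → rt
Reagents that add atoms: trimethylsulfonium iodide, C[S+](C)C.[I-]
Why: Base closes the chlorohydrin to the epoxide, and dimethylsulfonium methylide opens it at the terminus and eliminates dimethyl sulfide (one-carbon homologation of an epoxide to an allylic alcohol), leaving C6 untouched.

Step 5
Reactants: 9 (3R,5E)-8-[(tert-butyldimethylsilyl)oxy]-5-methylocta-1,5-dien-3-ol
Product: 10 (2R)-1-[(2R,3R)-3-{2-[(tert-butyldimethylsilyl)oxy]ethyl}-2-methyloxiran-2-yl]but-3-en-2-ol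
Conditions: Shi ketone from D-fructose (30 mol%), Oxone (2KHSO5·KHSO4·K2SO4), K2CO3, Bu4NHSO4 (cat.), aq. Na2B4O7–Na2EDTA, MeCN–CH2(OMe)2, 0 °C
Reagents that add atoms: potassium peroxymonosulfate (active part of Oxone), [K+].[O-]S(=O)(=O)OO
Why: Shi asymmetric epoxidation, in which the chiral dioxirane attacks only the electron-rich trisubstituted (E)-alkene through the spiro transition state and sets C3 and C4 as (R,R) under reagent control while the monosubstituted vinyl group is too slow to react.

Step 6
Reactants: 10 (2R)-1-[(2R,3R)-3-{2-[(tert-butyldimethylsilyl)oxy]ethyl}-2-methyloxiran-2-yl]but-3-en-2-ol; 11 2-(bromomethyl)prop-2-enoic acid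
Product: 12 (2R)-1-[(2R,3R)-3-{2-[(tert-butyldimethylsilyl)oxy]ethyl}-2-methyloxiran-2-yl]but-3-en-2-yl 2-(bromomethyl)prop-2-enoate
Conditions: DCC, DMAP (5 mol%), CH2Cl2, −20 → 0 °C
Reagents that add atoms: none
Why: Steglich esterification acylates the secondary allylic alcohol with retention at C6 under near-neutral conditions that spare the oxirane and the allylic bromide.

Step 7
Reactants: 12 (2R)-1-[(2R,3R)-3-{2-[(tert-butyldimethylsilyl)oxy]ethyl}-2-methyloxiran-2-yl]but-3-en-2-yl 2-(bromomethyl)prop-2-enoate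
Product: 13 (5R)-3-(bromomethyl)-5-{[(2R,3R)-3-{2-[(tert-butyldimethylsilyl)oxy]ethyl}-2-methyloxiran-2-yl]methyl}furan-2(5H)-one
Conditions: second-generation Grubbs catalyst (H2IMes)(PCy3)Cl2Ru=CHPh (5 mol%), CH2Cl2 (5 mM), 40 °C
Reagents that add atoms: none
Why: Ring-closing metathesis between the vinyl group and the 1,1-disubstituted acrylate forms the butenolide (C7=C11) with loss of ethene, and C6 is not touched.

Step 8
Reactants: 14 2-bromoprop-2-enal (2-bromoacrolein)
Product: 15 rac-2-(1-bromoethenyl)oxirane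
Conditions: Me3S+ I−, n-BuLi, THF, −78 → 0 °C
Reagents that add atoms: trimethylsulfonium iodide, C[S+](C)C.[I-]
Why: Corey–Chaykovsky epoxidation, in which the sulfonium ylide adds 1,2 to the enal and the betaine closes to the racemic vinyl epoxide.

Step 9
Reactants: 15 rac-2-(1-bromoethenyl)oxirane; 16 (4-methoxyphenyl)methanol
Product: 17 (2S)-3-bromo-2-[(4-methoxyphenyl)methoxy]but-3-en-1-ol
Conditions: Pd2(dba)3·CHCl3 (1 mol%), DACH-phenyl Trost ligand (3 mol%; antipode chosen for the 2S configuration of 17), Et3B (2 mol%), CH2Cl2, rt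
Reagents that add atoms: none
Why: Proposed new method: palladium-catalysed dynamic kinetic asymmetric etherification of a 2-bromo-substituted vinyl epoxide, in which zerovalent palladium bearing the chiral diphosphine ionises the strained allylic C–O bond of either enantiomer of 15 much faster than it inserts into the alkenyl C–Br bond, the two diastereomeric 2-bromo-π-allylpalladium alkoxides interconvert by π–σ–π isomerisation through the unsubstituted CH2 terminus, and the alkoxide and 16 form a borate on Et3B that delivers the PMB-oxy group intramolecularly to the adjacent (branched) allyl carbon of the faster-reacting complex, which sets C9 as (S) and forms the C9–O bond; the closest known reactions are the palladium/boron co-catalysed dynamic kinetic asymmetric addition of alcohols to butadiene and isoprene monoepoxides and Tsuji–Trost substitutions of 2-bromoallyl esters that keep the C–Br bond.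

Step 10
Reactants: 17 (2S)-3-bromo-2-[(4-methoxyphenyl)methoxy]but-3-en-1-ol
Product: 18 (2S)-3-bromo-2-[(4-methoxyphenyl)methoxy]but-3-enal
Conditions: Dess–Martin periodinane, CH2Cl2, 0 °C; filtered and used at once
Reagents that add atoms: none
Why: Dess–Martin oxidation of the primary alcohol is non-basic, so the α-alkoxy β,γ-unsaturated aldehyde is formed without epimerisation at C9 or migration of the double bond.

Step 11
Reactants: 13 (5R)-3-(bromomethyl)butenolide; 18 (2S)-3-bromo-2-[(4-methoxyphenyl)methoxy]but-3-enal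
Product: 20 (4R,5R)-4-[(1R,2S)-3-bromo-1-hydroxy-2-(4-methoxybenzyloxy)but-3-en-1-yl]-5-{[(2R,3R)-3-{2-[(tert-butyldimethylsilyl)oxy]ethyl}-2-methyloxiran-2-yl]methyl}-3-methylideneoxolan-2-one, via allylindium dibromide 19 (not isolated)
Conditions: indium powder (In, 1.5 equiv), THF–H2O (3:1), rt
Reagents that add atoms: none
Why: Barbier allylation in which the allylindium from 13 attacks the aldehyde through its γ-carbon (C7) in a chair Zimmerman–Traxler transition state on the butenolide face opposite the C6 side chain (C6/C7 trans), the ring-locked alkene geometry gives the C7/C8 relationship of the target, and chelation of indium by the PMB ether makes the (S)-aldehyde the matched partner (C8/C9 syn).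

Step 12
Reactants: 20 Barbier adduct
Product: 21 C8 O-tert-butyldimethylsilyl ether of 20
Conditions: TBSOTf, 2,6-lutidine, CH2Cl2, −78 °C
Reagents that add atoms: tert-butyldimethylsilyl triflate, CC(C)(C)[Si](C)(C)OS(=O)(=O)C(F)(F)F
Why: Silylation of the hindered C8 hydroxyl with the silyl triflate at low temperature blocks translactonisation and later oxidation at C8 and touches no stereocentre.

Step 13
Reactants: 21 bis-silyl ether
Product: 22 primary alcohol (21 without the primary TBS group; C1 hydroxyl free)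
Conditions: HF·pyridine, pyridine, THF, 0 °C
Reagents that add atoms: none
Why: Buffered HF·pyridine cleaves the unhindered primary silyl ether much faster than the hindered secondary one (chemoselective desilylation).

Step 14
Reactants: 22 primary alcohol
Product: 23 β,γ-epoxy aldehyde (C1 aldehyde of 22)
Conditions: Dess–Martin periodinane, pyridine, CH2Cl2, 0 °C; used crude
Reagents that add atoms: none
Why: Dess–Martin oxidation under buffered, essentially neutral conditions gives the C1 aldehyde without base-induced opening of the β,γ-epoxide.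

Step 15
Reactants: 23 β,γ-epoxy aldehyde
Product: 25 ten-membered allylic alcohol (C1 epimers), via alkenylchromium dichloride 24 (not isolated)
Conditions: CrCl2 (10 equiv), NiCl2 (2 mol%), DMSO–THF (3:1), 2 mM, slow addition, rt
Reagents that add atoms: none
Why: Intramolecular Nozaki–Hiyama–Kishi reaction in which nickel-catalysed activation of the alkenyl bromide and transmetalation to chromium give a non-basic, aldehyde-selective alkenylchromium that closes the ten-membered ring by forming C1–C10, the new C1 configuration being irrelevant because it is oxidised in step 20.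

Step 16
Reactants: 25 ten-membered allylic alcohol
Product: 26 C1 O-triethylsilyl ether of 25
Conditions: TESOTf, 2,6-lutidine, CH2Cl2, −78 °C
Reagents that add atoms: triethylsilyl triflate, CC[Si](CC)(CC)OS(=O)(=O)C(F)(F)F
Why: Silylation masks the C1 allylic alcohol so that only the C9 oxygen is free for acylation after the next step.

Step 17
Reactants: 26 C1 O-triethylsilyl ether
Product: 27 C9 alcohol (26 without the PMB group)
Conditions: DDQ, CH2Cl2–pH 7 buffer (10:1), 0 °C
Reagents that add atoms: none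
Why: Oxidative PMB cleavage by DDQ (hydride abstraction then hydrolysis of the oxocarbenium ion) frees the C9 hydroxyl with retention while silyl ethers, oxirane and enoate are inert.

Step 18
Reactants: 27 C9 alcohol; 28 angelic acid [(2Z)-2-methylbut-2-enoic acid]
Product: 30 C9 angelate of 27, via mixed anhydride 29 (not isolated)
Conditions: 28, 2,4,6-trichlorobenzoyl chloride, Et3N, toluene, rt; then 27, toluene, 75 °C
Reagents that add atoms: none
Why: Yamaguchi esterification without a nucleophilic amine catalyst acylates the C9 hydroxyl with retention and avoids the addition–elimination pathway that isomerises angelate to tiglate, and no ketone is yet present that a base could use to open the oxirane.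

Step 19
Reactants: 30 C9 angelate
Product: 31 C1,C8-diol (30 without both silyl groups)
Conditions: HF·pyridine, pyridine, THF, 0 °C → rt
Reagents that add atoms: none
Why: Acidic fluoride removes both silyl ethers without forming an alkoxide next to the angelate (no acyl migration) and the pyridine buffer protects the oxirane.

Step 20
Reactants: 31 C1,C8-diol
Product: 32 (3R,4R,6R,7R,8R,9R)-9-(angeloyloxy)-3,4-epoxy-8-hydroxy-1-oxogermacra-10(14),11(13)-dien-12,6-olide (CNP0348992.8)
Conditions: MnO2 (activated, 20 equiv), CH2Cl2, rt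
Reagents that add atoms: none
Why: Manganese dioxide oxidises only the allylic C1 alcohol (both epimers converge) to the cross-conjugated enone under neutral heterogeneous conditions and leaves the non-allylic C8 hydroxyl and the base-labile β,γ-epoxy ketone untouched.

**Compound list**
1 | pent-3-yn-1-ol | CC#CCCO | starting material
2 | tert-butyldimethyl(pent-3-yn-1-yloxy)silane | CC#CCCO[Si](C)(C)C(C)(C)C | intermediate
3 | chlorobis(cyclopentadienyl)[(2E)-5-(TBS-oxy)pent-2-en-2-yl]zirconium (formed in the flask; Cp drawn σ-bonded) | Cl[Zr](C1C=CC=C1)(C1C=CC=C1)/C(C)=C/CCO[Si](C)(C)C(C)(C)C | intermediate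
4 | tert-butyl{[(3E)-4-iodopent-3-en-1-yl]oxy}dimethylsilane | I/C(C)=C/CCO[Si](C)(C)C(C)(C)C | intermediate
5 | (R)-epichlorohydrin [(2R)-2-(chloromethyl)oxirane] | ClC[C@H]1CO1 | starting material
6 | alkenyllithium from 4 (Li in place of I; geometry retained; formed in the flask) | [Li]/C(C)=C/CCO[Si](C)(C)C(C)(C)C | intermediate
7 | (2R,4E)-7-[(tert-butyldimethylsilyl)oxy]-1-chloro-4-methylhept-4-en-2-ol | ClC[C@H](O)C/C(C)=C/CCO[Si](C)(C)C(C)(C)C | intermediate
8 | (2R)-2-[(2E)-5-{[tert-butyl(dimethyl)silyl]oxy}-2-methylpent-2-en-1-yl]oxirane (formed in the flask) | C1[C@H](O1)C/C(C)=C/CCO[Si](C)(C)C(C)(C)C | intermediate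
9 | (3R,5E)-8-[(tert-butyldimethylsilyl)oxy]-5-methylocta-1,5-dien-3-ol | C=C[C@H](O)C/C(C)=C/CCO[Si](C)(C)C(C)(C)C | intermediate
10 | (2R)-1-[(2R,3R)-3-{2-[(tert-butyldimethylsilyl)oxy]ethyl}-2-methyloxiran-2-yl]but-3-en-2-ol | C=C[C@H](O)C[C@@]1(C)O[C@@H]1CCO[Si](C)(C)C(C)(C)C | intermediate
11 | 2-(bromomethyl)prop-2-enoic acid | C=C(CBr)C(=O)O | starting material
12 | (2R)-1-[(2R,3R)-3-{2-[(tert-butyldimethylsilyl)oxy]ethyl}-2-methyloxiran-2-yl]but-3-en-2-yl 2-(bromomethyl)prop-2-enoate | C=C[C@H](OC(=O)C(=C)CBr)C[C@@]1(C)O[C@@H]1CCO[Si](C)(C)C(C)(C)C | intermediate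
13 | (5R)-3-(bromomethyl)-5-{[(2R,3R)-3-{2-[(tert-butyldimethylsilyl)oxy]ethyl}-2-methyloxiran-2-yl]methyl}furan-2(5H)-one | BrCC1=C[C@@H](C[C@@]2(C)O[C@@H]2CCO[Si](C)(C)C(C)(C)C)OC1=O | intermediate
14 | 2-bromoprop-2-enal (2-bromoacrolein) | C=C(Br)C=O | starting material
15 | rac-2-(1-bromoethenyl)oxirane | C=C(Br)C1CO1 | intermediate
16 | (4-methoxyphenyl)methanol (PMB alcohol) | COc1ccc(CO)cc1 | starting material
17 | (2S)-3-bromo-2-[(4-methoxyphenyl)methoxy]but-3-en-1-ol (its C2 is C9 of 32) | C=C(Br)[C@@H](OCc1ccc(OC)cc1)CO | intermediate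
18 | (2S)-3-bromo-2-[(4-methoxyphenyl)methoxy]but-3-enal | C=C(Br)[C@@H](OCc1ccc(OC)cc1)C=O | intermediate
19 | allylindium dibromide from 13 (InBr2 in place of Br; formed in the flask) | Br[In](Br)CC1=C[C@@H](C[C@@]2(C)O[C@@H]2CCO[Si](C)(C)C(C)(C)C)OC1=O | intermediate
20 | (4R,5R)-4-[(1R,2S)-3-bromo-1-hydroxy-2-(4-methoxybenzyloxy)but-3-en-1-yl]-5-{[(2R,3R)-3-{2-[(tert-butyldimethylsilyl)oxy]ethyl}-2-methyloxiran-2-yl]methyl}-3-methylideneoxolan-2-one | C=C1C(=O)O[C@H](C[C@@]2(C)O[C@@H]2CCO[Si](C)(C)C(C)(C)C)[C@H]1[C@@H](O)[C@H](OCc1ccc(OC)cc1)C(Br)=C | intermediate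
21 | 20 with the C8 hydroxyl as TBS ether | C=C1C(=O)O[C@H](C[C@@]2(C)O[C@@H]2CCO[Si](C)(C)C(C)(C)C)[C@H]1[C@@H](O[Si](C)(C)C(C)(C)C)[C@H](OCc1ccc(OC)cc1)C(Br)=C | intermediate
22 | 21 with the primary (C1) hydroxyl free | C=C1C(=O)O[C@H](C[C@@]2(C)O[C@@H]2CCO)[C@H]1[C@@H](O[Si](C)(C)C(C)(C)C)[C@H](OCc1ccc(OC)cc1)C(Br)=C | intermediate
23 | C1 aldehyde of 22 (β,γ-epoxy aldehyde) | C=C1C(=O)O[C@H](C[C@@]2(C)O[C@@H]2CC=O)[C@H]1[C@@H](O[Si](C)(C)C(C)(C)C)[C@H](OCc1ccc(OC)cc1)C(Br)=C | intermediate
24 | alkenylchromium dichloride from 23 (CrCl2 in place of the vinylic Br; formed in the flask) | C=C1C(=O)O[C@H](C[C@@]2(C)O[C@@H]2CC=O)[C@H]1[C@@H](O[Si](C)(C)C(C)(C)C)[C@H](OCc1ccc(OC)cc1)C(=C)[Cr](Cl)Cl | intermediate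
25 | 3,4-epoxy-1-hydroxy-9-(4-methoxybenzyloxy)-8-(tert-butyldimethylsilyloxy)germacra-10(14),11(13)-dien-12,6-olide, C3/C4/C6/C7/C8/C9 arranged as in 32, C1 epimers | C=C1C(=O)O[C@@H]2C[C@@]3(C)O[C@@H]3CC(O)C(=C)[C@@H](OCc4ccc(OC)cc4)[C@H](O[Si](C)(C)C(C)(C)C)[C@@H]12 | intermediate
26 | 25 with the C1 hydroxyl as TES ether | C=C1C(=O)O[C@@H]2C[C@@]3(C)O[C@@H]3CC(O[Si](CC)(CC)CC)C(=C)[C@@H](OCc4ccc(OC)cc4)[C@H](O[Si](C)(C)C(C)(C)C)[C@@H]12 | intermediate
27 | 26 with the C9 hydroxyl free | C=C1C(=O)O[C@@H]2C[C@@]3(C)O[C@@H]3CC(O[Si](CC)(CC)CC)C(=C)[C@@H](O)[C@H](O[Si](C)(C)C(C)(C)C)[C@@H]12 | intermediate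
28 | angelic acid [(2Z)-2-methylbut-2-enoic acid] | C/C=C(/C)C(=O)O | starting material
29 | angelic 2,4,6-trichlorobenzoic anhydride (formed in the flask) | C/C=C(/C)C(=O)OC(=O)c1c(Cl)cc(Cl)cc1Cl | intermediate
30 | 27 with the C9 hydroxyl as angelate | C=C1C(=O)O[C@@H]2C[C@@]3(C)O[C@@H]3CC(O[Si](CC)(CC)CC)C(=C)[C@@H](OC(=O)/C(C)=C\C)[C@H](O[Si](C)(C)C(C)(C)C)[C@@H]12 | intermediate
31 | 9-(angeloyloxy)-3,4-epoxy-1,8-dihydroxygermacra-10(14),11(13)-dien-12,6-olide, C1 epimers | C=C1C(=O)O[C@@H]2C[C@@]3(C)O[C@@H]3CC(O)C(=C)[C@@H](OC(=O)/C(C)=C\C)[C@H](O)[C@@H]12 | intermediate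
32 | (3R,4R,6R,7R,8R,9R)-9-(angeloyloxy)-3,4-epoxy-8-hydroxy-1-oxogermacra-10(14),11(13)-dien-12,6-olide (CNP0348992.8) | C=C1C(=O)O[C@@H]2C[C@@]3(C)O[C@@H]3CC(=O)C(=C)[C@@H](OC(=O)/C(C)=C\C)[C@H](O)[C@@H]12 | target

**Step count and risks**

Total: 20 steps. Longest linear sequence: 17 steps (steps 1–7, then 11–20); the aldehyde branch is steps 8–10.

The three steps most likely to fail:

Step 7. Metathesis of an electron-poor 1,1-disubstituted acrylate that carries an allylic bromide may be slow, or the bromide may degrade the ruthenium carbene. The fallback sets out from 10 and comes back at 13, and it brings in the bromine after the ring is made. Acylation of 10 with methacryloyl chloride (Et3N, CH2Cl2, 0 °C) gives the methacrylate ester F1. Ring-closing metathesis with the same ruthenium catalyst (toluene, 80 °C) gives the 3-methylbutenolide F2. Allylic oxidation of the butenolide methyl group with SeO2/t-BuOOH gives the 3-(hydroxymethyl)butenolide F3, and CBr4/PPh3 converts it into 13.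

Step 9 (the new step). Zerovalent palladium may insert into the C–Br bond, the linear ether may form, or the enantioselectivity may be low. The fallback uses known chemistry, sets out from 15 and comes back at 17. Hydrolytic kinetic resolution of 15 with the enantiomer of (salen)Co(OAc) that hydrolyses the (S)-epoxide (salen = N,N'-bis(3,5-di-tert-butylsalicylidene)-1,2-cyclohexanediamine dianion; 0.45 equiv H2O) gives (2S)-3-bromobut-3-ene-1,2-diol F4 and leaves the other epoxide enantiomer. Acetalisation with 4-methoxybenzaldehyde dimethyl acetal (PPTS cat.) gives the 4-methoxybenzylidene acetal F5. DIBAL-H (CH2Cl2, −78 → 0 °C) opens the acetal at the less hindered oxygen, which puts the PMB group on the secondary oxygen and gives 17.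

Step 11. Trivalent indium salts may open the trisubstituted oxirane, aldehyde 18 may epimerise or isomerise, and the C8 selectivity depends on chelation. The fallback sets out from 9 and comes back at 20, and it postpones the epoxidation until after the fragment union. Steglich esterification of 9 with 11 gives the dienyl ester F6, and ring-closing metathesis gives the alkene-bearing bromomethylbutenolide F7. The indium Barbier reaction of F7 with 18 gives the adduct F8. Shi epoxidation (ketone from D-fructose) of the only electron-rich trisubstituted alkene of F8 then gives 20.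

**Further compounds**
F1 | step 7 | (2R)-1-[(2R,3R)-3-{2-[(tert-butyldimethylsilyl)oxy]ethyl}-2-methyloxiran-2-yl]but-3-en-2-yl 2-methylprop-2-enoate | C=C[C@H](OC(=O)C(C)=C)C[C@@]1(C)O[C@@H]1CCO[Si](C)(C)C(C)(C)C
F2 | step 7 | (5R)-3-methyl-5-{[(2R,3R)-3-{2-[(tert-butyldimethylsilyl)oxy]ethyl}-2-methyloxiran-2-yl]methyl}furan-2(5H)-one | CC1=C[C@@H](C[C@@]2(C)O[C@@H]2CCO[Si](C)(C)C(C)(C)C)OC1=O
F3 | step 7 | (5R)-3-(hydroxymethyl)-5-{[(2R,3R)-3-{2-[(tert-butyldimethylsilyl)oxy]ethyl}-2-methyloxiran-2-yl]methyl}furan-2(5H)-one | OCC1=C[C@@H](C[C@@]2(C)O[C@@H]2CCO[Si](C)(C)C(C)(C)C)OC1=O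
F4 | step 9 | (2S)-3-bromobut-3-ene-1,2-diol | C=C(Br)[C@@H](O)CO
F5 | step 9 | (4S)-4-(1-bromoethenyl)-2-(4-methoxyphenyl)-1,3-dioxolane (both acetal epimers) | C=C(Br)[C@@H]1COC(c2ccc(OC)cc2)O1
F6 | step 11 | (3R,5E)-8-[(tert-butyldimethylsilyl)oxy]-5-methylocta-1,5-dien-3-yl 2-(bromomethyl)prop-2-enoate | C=C[C@H](OC(=O)C(=C)CBr)C/C(C)=C/CCO[Si](C)(C)C(C)(C)C
F7 | step 11 | (5R)-3-(bromomethyl)-5-[(2E)-5-{[tert-butyl(dimethyl)silyl]oxy}-2-methylpent-2-en-1-yl]furan-2(5H)-one | BrCC1=C[C@@H](C/C(C)=C/CCO[Si](C)(C)C(C)(C)C)OC1=O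
F8 | step 11 | 20 with the (E)-C3=C4 alkene in place of the oxirane | C=C1C(=O)O[C@H](C/C(C)=C/CCO[Si](C)(C)C(C)(C)C)[C@H]1[C@@H](O)[C@H](OCc1ccc(OC)cc1)C(Br)=C
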